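Watch the partner.

| setting | ash | larch | maple | Monday's | Sunday's | Saturday's | Friday's |
|---|---|---|---|---|---|---|---|
| starting material | 10 mM | 10 mM | 10 mM | 10 mM | 10 mM (fed, over 12 min) | 10 mM | 10 mM |
| partner | 20 mM | 13 mM | 30 mM | 20.0 mM (fed, over 12 min) | 20.0 mM | 20.0 mM | 20.0 mM (fed, over 80 s) |
| remark | run made earlier | run made earlier | run made earlier | all else is in the flask from the start; the feed brings no volume worth counting | all else is in the flask from the start; the feed brings no volume worth counting | everything together at the start | all else is in the flask from the start; the feed brings no volume worth counting |
| time |  |  |  | 15 min | 15 min | 15 min | 15 min |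

- ash (time / min: first product / %, bis adduct / %): 1.00: 34, 6; 3.00: 41, 18; 5.00: 39, 26; 8.00: 39, 30; 12.0: 35, 34; 15.0: 32, 38
- larch (time / min: first product / %, bis adduct / %): 2.00: 33, 7; 4.00: 36, 18; 6.00: 40, 15; 8.00: 40, 14; 10.0: 40, 15; 12.0: 42, 16
- maple (time / min: first product / %, bis adduct / %): 2.00: 42, 24; 4.00: 31, 38; 6.00: 23, 46; 8.00: 23, 55; 10.0: 22, 57; 12.0: 17, 53

(scatter of a reading: 2 percentage points)

1. the flask that comes out highest in share of first product in first product plus bis adduct, or "all alike" when all lie within 1.5 percentage points (Monday's / Sunday's / Saturday's / Friday's / all alike)
2. share of first product in first product plus bis adduct at the end, Monday's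
3. share of first product in first product plus bis adduct at the end, Sunday's
4. share of first product in first product plus bis adduct at the end, Saturday's
5. share of first product in first product plus bis adduct at the end, Friday's

- what was read earlier has a scatter of 2 percentage points, one standard deviation
- candidate steps: starting material + partner -> first product + released group; starting material + partner -> other mono adduct + released group; partner + first product -> bis adduct + released group; partner + other mono adduct -> bis adduct + released group; partner -> decomposed reagent

1. Partner leaves by three exits: it couples with starting material, it turns a mono adduct into bis adduct, or it decays alone. Coupling and decay both go with its first power, so its level cancels from their ratio. Call A the starting material in mM, and A* the fork level, the A at which coupling and decay take partner equally. With all starting material charged at the start, decay then costs A*·ln(charge/left).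

2. Take late maple as fully converted: first product plus bis adduct reads 75.7%, and the rest is unread other mono adduct.

3. Larch is flat from 8.00 min, so count all its partner as used. Its sum gives A left of 2.64 mM, and decay took 4.14 mM. So A* = 3.11 mM, the fork level.

4. Ash's first reading leaves A at 4.71 mM. So starting material lives 1.12 min in full partner, and partner's decay half-life is 5.00 min.

5. Draw A in Sunday's, taking coupling as settled. The feed is 0.833 mM min⁻¹, so A starts flat near 0.936 mM, below A*, and decay outruns coupling.

6. By my reckoning the knee comes when partner falls to 6.01 mM, at 5.57 min, where A reaches A*. On the same reckoning 1.53 mM has coupled by then.

7. Past the knee, suppose that between half and the whole of that partner goes to starting material. My reckoning leaves 24.6% to 54.7% of the starting material at the end.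

8. Bis adduct needs partner too. I reckon that ash, which has Saturday's recipe, still holds about 11.8 mM of partner at its first reading, more than Sunday's 6.01 mM at the knee, so I place Sunday's above Saturday's. This reckoning does not place Sunday's against Monday's.

The forecast gave 56%, 53%, 47% and 48% for Monday's, Sunday's, Saturday's and Friday's, and chose Monday's: “Monday's narrowly leads, though this is uncertain”.

The flasks give 56.3%, 61.8%, 49.6% and 49.8%, so Sunday's leads.

    starting material + partner → first product + released group (k = 0.555 M⁻¹ s⁻¹)
    starting material + partner → other mono adduct + released group (k = 0.193 M⁻¹ s⁻¹)
    partner + first product → bis adduct + released group (k = 0.296 M⁻¹ s⁻¹)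
    partner + other mono adduct → bis adduct + released group (k = 0.0158 M⁻¹ s⁻¹)
    partner → decomposed reagent (k = 0.00194 s⁻¹)

In Sunday's, decay ran first: at 7.50 min starting material stood at 2.26 mM, below A*, and decomposed reagent, 10.0 mM, was twice the released group. Partner, charged at twice the starting material, then became the limiting reagent: Sunday's ended with 2.17% of it, 39.3% starting material and 17.4% bis adduct. In the neighbour charged with 40 mM, 57.2% of the starting material stayed, A*·ln(charge/left) gives 1.74 mM of decay, and the flask holds 1.45 mM decomposed reagent.

The readings stem from a simulated flask for substances that don't exist; noise was put on by code.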